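The route rests on closing cyclopentane ring C through the C-2'–C-3' bond by SmI2-mediated intramolecular acyl substitution. In the precursor, C-3' is the carbonyl of a bridged γ-lactone to the tertiary O-7' of cyclohexane ring B, and C-2' is a primary iodide on the C-7a' arm. This temporary ring is possible because C-3', the C-1'/C-2' arm and O-7' are all cis on ring B. It locks C-3a', shields one face of C-5' during its quaternisation, and is opened in the step that forms the cis-hydrindanone. The freed O-7' later relays the C-6 carbonyl to carbon when triketone ring A is closed; methyl addition to C-3' completes ring C.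

Key step: step 13

Numbering (spiro[cyclohexane-1,5'-indene]): ring A = C-1 (spiro), C-2 (ketone), C-3 (methyl, prenyl), C-4 (enol), C-5 (acyl), C-6 (ketone); ring B = C-3a', C-4', C-5' (= C-1), C-6', C-7', C-7a'; ring C = C-1', C-2', C-3', C-3a', C-7a'.

Assumption: the (R,R)-configured ammonium catalyst of step 9 gives the (R)-malonate 18; if a model run shows the opposite sense, its enantiomer is used.

Assumption: compounds 1, 2, 7, 9, 12, 13, 15, 17 and 26 are bought.

Remark: 10 and 11 are carried as epimer mixtures at the ester-bearing carbon (future C-1), which is enolised in step 11.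

**Step 1**
Reactants: 1 3-{[tert-butyl(dimethyl)silyl]oxy}propanal; 2 ethyl 2-[bis(2,2,2-trifluoroethoxy)phosphoryl]propanoate
Product: 3 ethyl (2Z)-5-{[tert-butyl(dimethyl)silyl]oxy}-2-methylpent-2-enoate
Conditions: KHMDS, 18-crown-6, THF, −78 °C
Reagents that add atoms: none
Why: Still–Gennari variant of the Horner–Wadsworth–Emmons reaction, in which the electron-poor phosphonate makes oxaphosphetane collapse faster than equilibration and should give the Z-trisubstituted enoate that later places C-1' cis to C-6'.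

**Step 2**
Reactants: 3 Z-enoate
Product: 4 (2Z)-5-{[tert-butyl(dimethyl)silyl]oxy}-2-methylpent-2-en-1-ol
Conditions: DIBAL-H (2.2 equiv), CH2Cl2, −78 °C; aq. Rochelle salt
Reagents that add atoms: none
Why: Ester reduction by two hydride transfers at low temperature, which should leave the alkene geometry and the silyl ether untouched.

**Step 3**
Reactants: 4 Z-allylic alcohol
Product: 5 [(2R,3S)-3-(2-{[tert-butyl(dimethyl)silyl]oxy}ethyl)-2-methyloxiran-2-yl]methanol
Conditions: Ti(OiPr)4 (10 mol%), D-(−)-diisopropyl tartrate (12 mol%), t-BuOOH, 4 Å MS, CH2Cl2, −20 °C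
Reagents that add atoms: tert-butyl hydroperoxide, CC(C)(C)OO
Why: Sharpless asymmetric epoxidation; with the hydroxymethyl group drawn at the lower right the D-(−)-tartrate complex delivers oxygen to the upper face, which should set C-7' (R) and the epoxide carbon (S) that becomes C-7a' after inversion.

**Step 4**
Reactants: 5 epoxy alcohol
Product: 6 tert-butyl{2-[(2S,3S)-3-(iodomethyl)-3-methyloxiran-2-yl]ethoxy}dimethylsilane
Conditions: I2, PPh3, imidazole, CH2Cl2, 0 °C, dark
Reagents that add atoms: iodine, II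
Why: Appel-type iodination in which iodide displaces the alkoxyphosphonium group at the primary carbon, the epoxide being inert under these neutral conditions.

**Step 5**
Reactants: 6 epoxy iodide; 7 tert-butyl acetate
Product: 8 tert-butyl 3-[(2R,3S)-3-(2-{[tert-butyl(dimethyl)silyl]oxy}ethyl)-2-methyloxiran-2-yl]propanoate
Conditions: 7, LDA, THF, −78 °C; then 6, DMPU, −78 → −30 °C
Reagents that add atoms: none
Why: SN2 alkylation of the lithium ester enolate at the primary glycidylic iodide, which is more reactive than the trisubstituted epoxide; the tert-butyl ester is chosen because it will not lactonise in step 6.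

**Step 6**
Reactants: 8 epoxy ester; 9 methyl acrylate
Product: 11 tert-butyl (1S,5R,8S)-8-(2-{[tert-butyl(dimethyl)silyl]oxy}ethyl)-5-methyl-7-oxo-6-oxabicyclo[3.2.1]octane-3-carboxylate, via Michael adduct 10 (not isolated)
Conditions: LDA (1.05 equiv), THF, −78 °C; 9 (1.0 equiv, slow addition), −78 °C; then → 23 °C; 1 M HCl
Reagents that add atoms: none
Why: Michael-initiated ring closure followed by lactonisation: the Michael addition gives the methyl ester enolate at C-3a', which should open the epoxide at its less substituted carbon in a chair-like 6-endo SN2 (inversion sets C-7a'), and the tertiary alkoxide then lactonises onto the cis methyl ester, the epimerisable C-3a' funnelling into the bridged lactone while the tert-butyl ester stays inert.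

**Step 7**
Reactants: 12 2,2,5-trimethyl-1,3-dioxane-4,6-dione; 13 tert-butanol
Product: 14 3-tert-butoxy-2-methyl-3-oxopropanoic acid
Conditions: t-BuOH (solvent), reflux
Reagents that add atoms: none
Why: Thermal alcoholysis of the Meldrum's acid derivative opens the ring to the half ester with loss of acetone.

**Step 8**
Reactants: 14 half ester; 15 2,2-diphenylethanol
Product: 16 1-tert-butyl 3-(2,2-diphenylethyl) 2-methylpropanedioate
Conditions: DCC, DMAP (cat.), CH2Cl2, 0 → 23 °C
Reagents that add atoms: none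
Why: Steglich esterification through the O-acylisourea and the acylpyridinium ion; the α-centre is irrelevant because it is enolised in step 9.

**Step 9**
Reactants: 16 mixed malonate; 17 1-bromo-3-methylbut-2-ene
Product: 18 1-tert-butyl 3-(2,2-diphenylethyl) (2R)-2-methyl-2-(3-methylbut-2-en-1-yl)propanedioate
Conditions: (R,R)-3,4,5-trifluorophenyl-NAS bromide (5 mol%), 50% aq. KOH, toluene, −40 °C
Reagents that add atoms: none
Why: Asymmetric phase-transfer alkylation in which the chiral quaternary ammonium enolate ion pair exposes one face of the α-methylmalonate enolate to the allylic bromide, which should set the quaternary centre that becomes C-3, with the tert-butyl ester carbon as the future C-2.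

**Step 10**
Reactants: 18 (R)-diester
Product: 19 (2S)-3-(2,2-diphenylethoxy)-2-methyl-2-(3-methylbut-2-en-1-yl)-3-oxopropanoic acid
Conditions: TMSOTf, 2,6-lutidine, CH2Cl2, 0 °C; then H2O
Reagents that add atoms: none
Why: Silyl triflate mediated cleavage of the tert-butyl ester (loss of 2-methylpropene, hydrolysis of the silyl ester on work-up) under buffered non-protic conditions that should spare the prenyl alkene and the primary ester.

**Step 11**
Reactants: 11 bicyclic lactone; 19 (S)-acid
Product: 21 tert-butyl (1S,3R,5R,8S)-8-(2-{[tert-butyl(dimethyl)silyl]oxy}ethyl)-3-[(2S)-3-(2,2-diphenylethoxy)-2-methyl-2-(3-methylbut-2-en-1-yl)-3-oxopropanoyl]-5-methyl-7-oxo-6-oxabicyclo[3.2.1]octane-3-carboxylate, via acid chloride 20 (not isolated)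
Conditions: 19, 1-chloro-N,N,2-trimethylprop-1-en-1-amine, CH2Cl2, 0 → 23 °C, evaporate; 11, LDA, THF, −78 → −40 °C; add crude 20 at −78 °C
Reagents that add atoms: none
Why: Claisen-type C-acylation of the lithium ester enolate (both epimers of 11 give the same enolate): the lactone bridge shields the endo face, so the acyl group should enter exo and push the tert-butyl ester endo, which sets the spiro centre C-1 (= C-5') with the future C-6 carbon cis to O-7'; the lactone cannot enolise because its α-carbon is a bridgehead.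

**Step 12**
Reactants: 21 acylated lactone
Product: 23 tert-butyl (1S,3R,5R,8S)-3-[(2S)-3-(2,2-diphenylethoxy)-2-methyl-2-(3-methylbut-2-en-1-yl)-3-oxopropanoyl]-8-(2-iodoethyl)-5-methyl-7-oxo-6-oxabicyclo[3.2.1]octane-3-carboxylate, via hydroxy lactone 22 (not isolated)
Conditions: HF·pyridine, pyridine, THF, 0 °C; extractive work-up; then I2, PPh3, imidazole, CH2Cl2, 0 °C
Reagents that add atoms: iodine, II
Why: Fluoride-mediated desilylation followed at once by Appel-type iodination, so that the primary alcohol has no time to translactonise onto the bridged lactone.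

**Step 13**
Reactants: 23 iodo lactone
Product: 24 tert-butyl (3aS,4R,6R,7aS)-6-[(2S)-3-(2,2-diphenylethoxy)-2-methyl-2-(3-methylbut-2-en-1-yl)-3-oxopropanoyl]-4-hydroxy-4-methyl-1-oxooctahydro-1H-indene-6-carboxylate
Conditions: SmI2 (2.2 equiv), Fe(dbm)3 (2 mol%), THF, −30 → 0 °C; pH 7 phosphate buffer, 0 °C
Reagents that add atoms: none
Why: SmI2 with catalytic Fe(dbm)3 reduces the primary iodide to an alkylsamarium species at C-2' that adds 5-exo-trig to the lactone carbonyl C-3', and the tetrahedral samarium hemiketalate collapses with loss of the O-7' alkoxide to give the cyclopentanone, so ring C is closed through the C-2'–C-3' bond. The closest known reaction type is the SmI2-promoted intramolecular nucleophilic acyl substitution of halo esters and halo lactones. No new stereocentre is formed: the cis ring fusion is inherited from the lactone, in which C-3a' is a non-enolisable bridgehead and the iodoethyl arm on the one-carbon bridge C-7a' lies syn to the lactone and gauche to C-3'. The step needs chemoselectivity for the lactone over the tert-butyl ester, the diphenylethyl ester and the C-2 ketone, which the five-membered transition state (the alternatives would be seven-membered or larger) and the quaternary flanks of those carbonyls should secure. Over-reduction of the new ketone is limited by using just over two equivalents of SmI2 and by the ketone staying masked as the hemiketalate until work-up.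

**Step 14**
Reactants: 24 hydroxy ketone
Product: 25 tert-butyl (1R,3aS,4R,6R,7aS)-6-[(2S)-3-(2,2-diphenylethoxy)-2-methyl-2-(3-methylbut-2-en-1-yl)-3-oxopropanoyl]-1,4-dihydroxy-1,4-dimethyloctahydro-1H-indene-6-carboxylate
Conditions: CeCl3, MeMgBr (3 equiv), THF, −78 °C; aq. NH4Cl at −78 °C
Reagents that add atoms: methylmagnesium bromide, C[Mg]Br
Why: Organocerium 1,2-addition is non-basic and selective for the cyclopentanone over the esters and the doubly neopentylic C-2 ketone; attack from the convex face of the cis-hydrindanone, syn to H-3a', should place the methyl group anti to ring B and the hydroxyl on the concave face, which sets C-3'.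

**Step 15**
Reactants: 26 (2S)-2-methylbutanoic acid
Product: 27 (3S)-3-methylpentan-2-one
Conditions: MeLi (2.1 equiv), Et2O, 0 °C; inverse quench into cold 1 M HCl
Reagents that add atoms: methyllithium, [Li]C
Why: Carboxylate to methyl ketone conversion: addition stops at the dilithium ketone hydrate, which releases the ketone only on quenching, so the α-stereocentre should not be enolised.

**Step 16**
Reactants: 25 diol diester; 27 (3S)-3-methylpentan-2-one
Product: 30 target, via keto lactone 28 (not isolated), via diketone 29 (not isolated)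
Conditions: LiHMDS (2.1 equiv), THF, 0 → 23 °C; −78 °C, lithium enolate of 27 (LDA, THF, −78 °C; 1.5 equiv), → 0 °C, then 40 °C; 1 M HCl
Reagents that add atoms: none
Why: Three acyl transfers in sequence: the O-7' alkoxide lactonises onto the cis tert-butyl ester, the kinetic methyl-side enolate of 27 opens this lactone in a Claisen condensation and so hands the C-6 carbonyl over to carbon, and the resulting β-diketonate closes ring A by Dieckmann condensation onto the C-4 ester, driven by formation of the triketonate; no stereocentre is formed, and the side-chain centre should survive because ketone and enolate are kept cold until consumed (a δ-lactone through O-3' in place of 28 would converge on the same product).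

**Compound list**

1 | 3-{[tert-butyl(dimethyl)silyl]oxy}propanal | O=CCCO[Si](C)(C)C(C)(C)C | starting material
2 | ethyl 2-[bis(2,2,2-trifluoroethoxy)phosphoryl]propanoate | CCOC(=O)C(C)P(=O)(OCC(F)(F)F)OCC(F)(F)F | starting material
3 | ethyl (2Z)-5-{[tert-butyl(dimethyl)silyl]oxy}-2-methylpent-2-enoate | CCOC(=O)/C(C)=C\CCO[Si](C)(C)C(C)(C)C | intermediate
4 | (2Z)-5-{[tert-butyl(dimethyl)silyl]oxy}-2-methylpent-2-en-1-ol | OC/C(C)=C\CCO[Si](C)(C)C(C)(C)C | intermediate
5 | [(2R,3S)-3-(2-{[tert-butyl(dimethyl)silyl]oxy}ethyl)-2-methyloxiran-2-yl]methanol | OC[C@@]1(C)O[C@H]1CCO[Si](C)(C)C(C)(C)C | intermediate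
6 | tert-butyl{2-[(2S,3S)-3-(iodomethyl)-3-methyloxiran-2-yl]ethoxy}dimethylsilane | IC[C@@]1(C)O[C@H]1CCO[Si](C)(C)C(C)(C)C | intermediate
7 | tert-butyl acetate | CC(=O)OC(C)(C)C | starting material
8 | tert-butyl 3-[(2R,3S)-3-(2-{[tert-butyl(dimethyl)silyl]oxy}ethyl)-2-methyloxiran-2-yl]propanoate | CC(C)(C)OC(=O)CC[C@@]1(C)O[C@H]1CCO[Si](C)(C)C(C)(C)C | intermediate
9 | methyl acrylate | C=CC(=O)OC | starting material
10 | 1-tert-butyl 5-methyl 2-{[(2R,3S)-3-(2-{[tert-butyl(dimethyl)silyl]oxy}ethyl)-2-methyloxiran-2-yl]methyl}pentanedioate (both C-2 epimers) | COC(=O)CCC(C[C@@]1(C)O[C@H]1CCO[Si](C)(C)C(C)(C)C)C(=O)OC(C)(C)C | intermediate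
11 | tert-butyl (1S,5R,8S)-8-(2-{[tert-butyl(dimethyl)silyl]oxy}ethyl)-5-methyl-7-oxo-6-oxabicyclo[3.2.1]octane-3-carboxylate (both C-3 epimers) | O=C1O[C@]2(C)CC(C(=O)OC(C)(C)C)C[C@H]1[C@@H]2CCO[Si](C)(C)C(C)(C)C | intermediate
12 | 2,2,5-trimethyl-1,3-dioxane-4,6-dione | CC1C(=O)OC(C)(C)OC1=O | starting material
13 | tert-butanol | CC(C)(C)O | starting material
14 | 3-tert-butoxy-2-methyl-3-oxopropanoic acid (racemic) | CC(C(=O)O)C(=O)OC(C)(C)C | intermediate
15 | 2,2-diphenylethanol | OCC(c1ccccc1)c1ccccc1 | starting material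
16 | 1-tert-butyl 3-(2,2-diphenylethyl) 2-methylpropanedioate (racemic) | CC(C(=O)OC(C)(C)C)C(=O)OCC(c1ccccc1)c1ccccc1 | intermediate
17 | 1-bromo-3-methylbut-2-ene | CC(C)=CCBr | starting material
18 | 1-tert-butyl 3-(2,2-diphenylethyl) (2R)-2-methyl-2-(3-methylbut-2-en-1-yl)propanedioate | CC(C)(C)OC(=O)[C@](C)(CC=C(C)C)C(=O)OCC(c1ccccc1)c1ccccc1 | intermediate
19 | (2S)-3-(2,2-diphenylethoxy)-2-methyl-2-(3-methylbut-2-en-1-yl)-3-oxopropanoic acid | OC(=O)[C@](C)(CC=C(C)C)C(=O)OCC(c1ccccc1)c1ccccc1 | intermediate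
20 | 2,2-diphenylethyl (2R)-2-(chlorocarbonyl)-2,5-dimethylhex-4-enoate | ClC(=O)[C@](C)(CC=C(C)C)C(=O)OCC(c1ccccc1)c1ccccc1 | intermediate
21 | tert-butyl (1S,3R,5R,8S)-8-(2-{[tert-butyl(dimethyl)silyl]oxy}ethyl)-3-[(2S)-3-(2,2-diphenylethoxy)-2-methyl-2-(3-methylbut-2-en-1-yl)-3-oxopropanoyl]-5-methyl-7-oxo-6-oxabicyclo[3.2.1]octane-3-carboxylate (acyl group exo, tert-butyl ester endo to the lactone bridge) | O=C1O[C@]2(C)C[C@@](C(=O)OC(C)(C)C)(C(=O)[C@](C)(CC=C(C)C)C(=O)OCC(c3ccccc3)c4ccccc4)C[C@H]1[C@@H]2CCO[Si](C)(C)C(C)(C)C | intermediate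
22 | tert-butyl (1S,3R,5R,8S)-3-[(2S)-3-(2,2-diphenylethoxy)-2-methyl-2-(3-methylbut-2-en-1-yl)-3-oxopropanoyl]-8-(2-hydroxyethyl)-5-methyl-7-oxo-6-oxabicyclo[3.2.1]octane-3-carboxylate | O=C1O[C@]2(C)C[C@@](C(=O)OC(C)(C)C)(C(=O)[C@](C)(CC=C(C)C)C(=O)OCC(c3ccccc3)c4ccccc4)C[C@H]1[C@@H]2CCO | intermediate
23 | tert-butyl (1S,3R,5R,8S)-3-[(2S)-3-(2,2-diphenylethoxy)-2-methyl-2-(3-methylbut-2-en-1-yl)-3-oxopropanoyl]-8-(2-iodoethyl)-5-methyl-7-oxo-6-oxabicyclo[3.2.1]octane-3-carboxylate | O=C1O[C@]2(C)C[C@@](C(=O)OC(C)(C)C)(C(=O)[C@](C)(CC=C(C)C)C(=O)OCC(c3ccccc3)c4ccccc4)C[C@H]1[C@@H]2CCI | intermediate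
24 | tert-butyl (3aS,4R,6R,7aS)-6-[(2S)-3-(2,2-diphenylethoxy)-2-methyl-2-(3-methylbut-2-en-1-yl)-3-oxopropanoyl]-4-hydroxy-4-methyl-1-oxooctahydro-1H-indene-6-carboxylate (cis ring fusion) | CC(C)(C)OC(=O)[C@@]2(C[C@H]3[C@H](CCC3=O)[C@](C)(O)C2)C(=O)[C@](C)(CC=C(C)C)C(=O)OCC(c4ccccc4)c5ccccc5 | intermediate
25 | tert-butyl (1R,3aS,4R,6R,7aS)-6-[(2S)-3-(2,2-diphenylethoxy)-2-methyl-2-(3-methylbut-2-en-1-yl)-3-oxopropanoyl]-1,4-dihydroxy-1,4-dimethyloctahydro-1H-indene-6-carboxylate | CC(C)(C)OC(=O)[C@@]2(C[C@H]3[C@H](CC[C@@]3(C)O)[C@](C)(O)C2)C(=O)[C@](C)(CC=C(C)C)C(=O)OCC(c4ccccc4)c5ccccc5 | intermediate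
26 | (2S)-2-methylbutanoic acid | CC[C@H](C)C(O)=O | starting material
27 | (3S)-3-methylpentan-2-one | CC[C@H](C)C(C)=O | intermediate
28 | keto lactone: γ-lactone of 25 between O-7' and the C-6 carboxyl carbon (6-oxabicyclo[3.2.1]octan-7-one carrying the cis-fused cyclopentane with the C-3' tertiary alcohol and the exo keto ester side chain) | O=C1O[C@]2(C)C[C@@]1(C(=O)[C@](C)(CC=C(C)C)C(=O)OCC(c4ccccc4)c5ccccc5)C[C@H]3[C@@H]2CC[C@@]3(C)O | intermediate
29 | diketone: 28 opened at C-6 by the enolate of 27, i.e. the hydrindane diol whose quaternary C-1 carries the (4S)-4-methyl-3-oxohexanoyl group and the keto ester side chain | CC[C@H](C)C(=O)CC(=O)[C@@]2(C[C@H]3[C@H](CC[C@@]3(C)O)[C@](C)(O)C2)C(=O)[C@](C)(CC=C(C)C)C(=O)OCC(c4ccccc4)c5ccccc5 | intermediate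
30 | (1R,3R,3'R,3a'S,7'R,7a'S)-4,3',7'-trihydroxy-3,3',7'-trimethyl-5-[(2S)-2-methylbutanoyl]-3-(3-methylbut-2-en-1-yl)octahydrospiro[cyclohex-4-ene-1,5'-indene]-2,6-dione | CC[C@H](C)C(=O)C1=C(O)[C@@](C)(CC=C(C)C)C(=O)[C@]2(C[C@H]3[C@H](CC[C@@]3(C)O)[C@](C)(O)C2)C1=O | target

Total step count: 16. Longest linear sequence: 11 (steps 1–6, 11–14 and 16).

**Steps most likely to fail**

Step 13 may fail by protonation of the alkylsamarium species before it reaches the lactone carbonyl, or by electron transfer to the keto ester part of the molecule. The fallback replaces the reductive closure by a carbanion acylation. From iodide 23, displacement with sodium benzenesulfinate (DMF, 23 °C) would give the sulfone F1. Deprotonation next to sulfur (LDA, 2.1 equiv, THF, −78 → −30 °C, cold quench) should lead to Claisen-type attack on the lactone carbonyl and close ring C as the β-keto sulfone F2, whose stabilised anion cannot add a second time. Reductive desulfonylation with aluminium amalgam in aqueous THF returns to 24.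

Step 11 may fail by O-acylation of the enolate, or by no reaction at all, because both the enolate carbon and the acid chloride are heavily hindered. The fallback makes the same bond by aldol addition and oxidation. Acid chloride 20 is reduced with LiAlH(O-t-Bu)3 (THF, −78 °C) to the aldehyde F3. Addition of the lithium enolate of 11 (exo face, as before) would give the β-hydroxy ester F4. Oxidation with Dess–Martin periodinane returns to 21.

Step 6 may fail by oligomerisation of the acrylate, or because the ester enolate is too sluggish to open the epoxide at the secondary carbon. The fallback closes ring B with a nitrile-stabilised carbanion instead. From 8, Michael addition of the enolate to acrylonitrile (LDA, THF, −78 °C) gives the cyano ester F5. Epoxynitrile cyclisation (KHMDS, toluene, 0 → 23 °C), with attack at the less substituted epoxide carbon, would give the hydroxy nitrile F6. Base-catalysed addition of the cis tertiary alkoxide to the nitrile (t-BuOK cat., THF) and hydrolysis of the cyclic imidate with dilute aqueous acid returns to lactone 11.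

**Further compounds**

F1 | step 13 | tert-butyl (1S,3R,5R,8S)-3-[(2S)-3-(2,2-diphenylethoxy)-2-methyl-2-(3-methylbut-2-en-1-yl)-3-oxopropanoyl]-5-methyl-7-oxo-8-[2-(phenylsulfonyl)ethyl]-6-oxabicyclo[3.2.1]octane-3-carboxylate | O=C1O[C@]2(C)C[C@@](C(=O)OC(C)(C)C)(C(=O)[C@](C)(CC=C(C)C)C(=O)OCC(c3ccccc3)c4ccccc4)C[C@H]1[C@@H]2CCS(=O)(=O)c5ccccc5
F2 | step 13 | tert-butyl (3aS,4R,6R,7aS)-6-[(2S)-3-(2,2-diphenylethoxy)-2-methyl-2-(3-methylbut-2-en-1-yl)-3-oxopropanoyl]-4-hydroxy-4-methyl-1-oxo-2-(phenylsulfonyl)octahydro-1H-indene-6-carboxylate (C-2 epimers) | CC(C)(C)OC(=O)[C@@]2(C[C@H]3[C@H](CC(S(=O)(=O)c6ccccc6)C3=O)[C@](C)(O)C2)C(=O)[C@](C)(CC=C(C)C)C(=O)OCC(c4ccccc4)c5ccccc5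
F3 | step 11 | 2,2-diphenylethyl (2S)-2-formyl-2,5-dimethylhex-4-enoate | O=C[C@](C)(CC=C(C)C)C(=O)OCC(c1ccccc1)c1ccccc1
F4 | step 11 | tert-butyl (1S,3R,5R,8S)-8-(2-{[tert-butyl(dimethyl)silyl]oxy}ethyl)-3-[(2S)-3-(2,2-diphenylethoxy)-1-hydroxy-2-methyl-2-(3-methylbut-2-en-1-yl)-3-oxopropyl]-5-methyl-7-oxo-6-oxabicyclo[3.2.1]octane-3-carboxylate (carbinol epimers) | O=C1O[C@]2(C)C[C@@](C(=O)OC(C)(C)C)(C(O)[C@](C)(CC=C(C)C)C(=O)OCC(c3ccccc3)c4ccccc4)C[C@H]1[C@@H]2CCO[Si](C)(C)C(C)(C)C
F5 | step 6 | tert-butyl 4-cyano-2-{[(2R,3S)-3-(2-{[tert-butyl(dimethyl)silyl]oxy}ethyl)-2-methyloxiran-2-yl]methyl}butanoate (C-2 epimers) | N#CCCC(C[C@@]1(C)O[C@H]1CCO[Si](C)(C)C(C)(C)C)C(=O)OC(C)(C)C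
F6 | step 6 | tert-butyl (3S,4S,5R)-4-(2-{[tert-butyl(dimethyl)silyl]oxy}ethyl)-3-cyano-5-hydroxy-5-methylcyclohexane-1-carboxylate (C-1 epimers) | CC(C)(C)OC(=O)C1C[C@H](C#N)[C@H](CCO[Si](C)(C)C(C)(C)C)[C@](C)(O)C1
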